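## Structural features

The target is a 3,3'-linked biflavanone. Unit 1 is a 5,7-dihydroxy-2-(4-methoxyphenyl)chroman-4-one and unit 2 (primed locants) is a 5,7-dihydroxy-2-(4-hydroxyphenyl)chroman-4-one, joined by the single bond C3–C3'. The four stereocentres C2, C3, C3' and C2' form one unbroken chain with the configuration (2S,3R,3'S,2'S), so ring C of unit 1 is 2,3-trans and ring C of unit 2 is 2',3'-cis. C3 and C3' are each alpha to a ketone and beta to an aryloxy oxygen, so base can epimerise them or open either ring C by beta-elimination of the phenoxide, and the cis unit is the arrangement such equilibration would destroy. C2 and C2' are benzylic ether carbons with para-oxygenated aryl groups and can ionise in strong acid, and the two phloroglucinol-type rings are very electron-rich. One methyl ether must stay distinct from five free phenols, so no ether-cleaving reagent can be used at the end. The real difficulty is the relative configuration across C3–C3' together with the cis relationship in unit 2. The key step uses the fact that C4 of unit 1 and the oxygen on C2' are 1,4-related through C3 and C3': they can be tied as a five-membered lactone C4(=O)–C3–C3'–C2'–O whose all-trans substitution fixes C3, C3' and C2', and an aryllithium at C4a of ring A then turns that lactone carbonyl into the C4 ketone, closing ring C of unit 1 and returning the oxygen to C2'.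

## Logic of the disconnections

**22 ⇒ 21.** Bonds cut: the five phenolic O–CH2Ph bonds. Every phenol is carried as a benzyl ether so that one neutral hydrogenolysis ends the synthesis and the methyl ether is never at risk. The gain is that all earlier intermediates are non-phenolic and not prone to oxidation. The forward step must stay neutral and must spare the benzylic ring C–O bonds at C2 and C2'.

**21 ⇒ 19 ⇒ 18.** Bonds cut: C4'–C4a', then the O–C(CH3)3 bond of the ester. Ring A' of 19 is a 1,3,5-trioxygenated benzene, so acylation ortho to the ether oxygen is the easiest aryl–carbon bond to make, and it leaves C2' and C3' untouched. Unit 2 is thereby reduced to an open-chain beta-aryloxy acid. The forward steps must not enolise C3' or ionise C2', and the ester must be cleaved without free tert-butyl cations that would alkylate the trioxygenated ring.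

**18 ⇒ 16 + 17.** Bond cut: O1'–C8a'. Making the aryl–oxygen bond (not the alkyl–oxygen bond) keeps the C2'–O bond and its configuration, so the cis unit follows from the trans lactone. The gain is that 17 is symmetrical and 16 is the direct product of the key step. The demand is a C–O coupling of a hindered secondary benzylic alcohol beside a base-sensitive chromanone and a beta-hydroxy ester.

**16 ⇒ 14 (key).** Bond cut: C4–C4a, and the C4 carbonyl is reconnected to the C2' oxygen. Three stereocentres (C3, C3', C2') become the ring substitution of one trans,trans-trisubstituted butyrolactone, and the unit 1 chromanone does not exist while strong-base chemistry is done. The forward step needs halogen–lithium exchange faster than any proton transfer or carbonyl addition, attack on the lactone and not on the ester, and a bromine placed between the ether oxygen and a benzyloxy group.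

**14 ⇒ 11 + 13; 13 ⇒ 12.** Bonds cut: the alkyl–oxygen bond C2–O1, then C–Br. An invertive etherification joins ring A to C2 and sets C2 from a carbinol. This demands the (R)-carbinol in 11, a clean SN2 process at an ionisable anisyl carbinol without beta-elimination, and bromination of 12 only ortho to the hydroxyl.

**11 ⇒ 10 ⇒ 8 + 9.** Bonds cut: C2–H, then C2–C3. A one-step aldol of the lactone enolate through a closed transition state would favour the anti carbinol, which is the wrong epimer for an invertive etherification, and with poor control. Going through the ketone lets a chiral catalyst set C2, while C3 (epimerisable in 10) settles trans to the C3' ester. The forward steps need enolisation at the lactone CH2 and not at C3'–H, and catalyst control that agrees with the substrate.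

**8 ⇒ 7 ⇒ 6.** Bonds cut: the ester O–C(CH3)3 bond and the exocyclic N–acyl bond. A tert-butyl ester is the carboxyl form that resists enolate and organolithium chemistry and is not readily enolised at C3'. The imide must go first because its alpha-proton would be removed before that of the lactone. The demand is cleavage and esterification without epimerising C3' or opening the lactone by elimination.

**6 ⇒ 3 + 4; 3 ⇒ 1 + 2.** Bonds cut: C3'–C2' (aldol), the lactone acyl–oxygen bond, and N–acyl. An auxiliary-controlled syn aldol of a succinate sets C3' and C2' in absolute terms, and lactonisation of a syn adduct gives the trans lactone. The demand is enolisation on the imide side only.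

## Other disconnections considered

**Alternative 1:** The cut is at the C2–aryl bond and at C3–C3', so unit 1 comes from 5,7-bis(benzyloxy)chromone A2.
- Forward key step: a three-component coupling under rhodium catalysis with a chiral bisphosphine. (4-Methoxyphenyl)zinc chloride A3 adds to C2 of A2, and the zinc enolate is alkylated at C3 by 2-bromo-1-[2,4-bis(benzyloxy)-6-fluorophenyl]ethan-1-one A4 on the face away from the new aryl group, to give the trans diketone A1.
- In its favour: two skeletal bonds and the trans relationship in one operation, and C2 set by a catalyst instead of an auxiliary. Ring A' arrives with a fluorine that would let the C2' alkoxide close O1'–C8a' by intramolecular substitution activated by the ortho ketone.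
- Against it here: the zinc enolate of a chromanone is a weak nucleophile and can expel the ring A phenoxide. C3'–C2' must still be made by an aldol of A1 with 4, where two enolisable positions compete and C3' and C2' have no controlling element, under base that can epimerise C3.
- Comparison: on structure it is equal for the trans unit 1 but weaker for the C3–C3' relationship and the cis unit 2, which the chosen plan locks in a ring before either ketone exists. On mechanism its O1'–C8a' closure (intramolecular, ketone-activated) is better than the intermolecular palladium coupling of step 10. On step economy it is clearly better, at roughly half the number of steps.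

**Alternative 2:** The cut removes ring A of unit 1 (C4a–C5 and C8–C8a).
- Forward key step: 1,1-dimethoxy-3-(trimethylsilyloxy)buta-1,3-diene A6 adds in a Diels–Alder reaction across the brominated enol-ether double bond of methyl 2-[(2S,3R)-5-bromo-2-(4-methoxyphenyl)-4-oxo-3,4-dihydro-2H-pyran-3-yl]acetate A7, and two eliminations aromatise the adduct to the chromanone A5.
- In its favour: the substitution pattern of ring A follows from the polarity of diene and dienophile, with the C5 and C7 oxygens already differentiated. No halogenated phenol and no organolithium are needed, and C2 of A7 could come from a catalytic asymmetric hetero-Diels–Alder reaction.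
- Against it here: it builds a ring that the chosen plan buys ready-made in 12 and 17. A7 is a vinylogous ester and a reluctant dienophile, and heating endangers C3. The C5 methyl ether must later be cleaved beside the anisyl ether. All of unit 2, including C3' and C2', is still to be built from the acetate arm without control.
- Comparison: on structure it is better than step 7 of the chosen plan for ring A regiochemistry, equal for the trans unit 1, and weaker for C3' and C2'. On mechanism a neutral pericyclic step is at least the equal of an organolithium step in mildness, if it proceeds at moderate temperature. On step economy it is worse.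

**Alternative 3:** The cut goes through O1–C2 and C3–C4 of ring C of unit 1.
- Forward key step: acid converts 2,4-bis(benzyloxy)-6-hydroxybenzaldehyde A9 and trimethyl orthoformate A11 into an alpha-methoxy ortho-quinone methide. This adds in an inverse-demand hetero-Diels–Alder reaction across methyl (E)-4-(4-methoxyphenyl)but-3-enoate A10 under a chiral phosphoric acid to give the 4-methoxychroman A8 (2,3-trans, 3,4-trans).
- In its favour: it is convergent, with ring C made from two simple components without strong base or metal. The trans relationship follows stereospecifically from the alkene geometry, which is better founded than an inversion at an ionisable carbinol (step 8). Ring A regiochemistry is fixed by the aldehyde.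
- Against it here: facial control must come from an ion pair between the acid and a cationic heterodiene, with an alkene that offers no hydrogen-bond handle. A10 can slip into conjugation with its ester. C4 arrives at the alcohol oxidation level, so hydrolysis and oxidation must follow. Unit 2 again has to be grown from the acetate arm with C3' and C2' uncontrolled.
- Comparison: on structure it is equal or better for unit 1 and weaker for the C3–C3' relationship and the cis unit. On mechanism it is milder than the chosen key step. On step economy it is similar or worse once the oxidation-state correction and the construction of unit 2 are counted.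

Key step: step 9

Remark: the locants C2, C3, C4, C4a (unit 1) and C2', C3', C4', C4a' (unit 2) are those of the two chromanones of the target and are used for the same atoms in every intermediate; 12 and 17 are taken as purchasable.

## Route

Step 1
Reactants: 1 (S)-4-benzyl-1,3-oxazolidin-2-one; 2 methyl 4-chloro-4-oxobutanoate
Product: 3 methyl 4-[(4S)-4-benzyl-2-oxo-1,3-oxazolidin-3-yl]-4-oxobutanoate
Conditions: n-BuLi, THF, −78 °C; then 2, −78 → 0 °C
Reagents that add atoms: none
Why: N-acylation of the lithiated oxazolidinone by an acid chloride; the acyl chloride reacts far faster than the methyl ester at the other end, so only the imide should form.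

Step 2
Reactants: 3 methyl 4-[(4S)-4-benzyl-2-oxo-1,3-oxazolidin-3-yl]-4-oxobutanoate; 4 4-(benzyloxy)benzaldehyde
Product: 6 (4S)-4-benzyl-3-{[(2S,3S)-2-[4-(benzyloxy)phenyl]-5-oxotetrahydrofuran-3-yl]carbonyl}-1,3-oxazolidin-2-one, via syn-aldol hydroxy ester 5 (not isolated)
Conditions: Bu2BOTf, i-Pr2NEt, CH2Cl2, −78 → 0 °C; 4, −78 → 0 °C; pH 7 buffer–MeOH–30% H2O2, 0 °C; crude in CH2Cl2, PPTS (cat.), rt
Reagents that add atoms: none
Why: Oxazolidinone-controlled syn aldol: the boron triflate and amine enolise only the imide side to the (Z)-boron enolate, and the chair transition state with the aldehyde on the face away from the benzyl group should set C3' and C2' as (S,S). The gamma-hydroxy methyl ester 5 then lactonises with loss of methanol, and a syn adduct of this kind closes to the trans-2,3-disubstituted lactone.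

Step 3
Reactants: 6 (4S)-4-benzyl-3-{[(2S,3S)-2-[4-(benzyloxy)phenyl]-5-oxotetrahydrofuran-3-yl]carbonyl}-1,3-oxazolidin-2-one
Product: 7 (2S,3S)-2-[4-(benzyloxy)phenyl]-5-oxotetrahydrofuran-3-carboxylic acid
Conditions: LiOH, 30% H2O2, THF–H2O, 0 °C; Na2SO3; 1 M HCl to pH 2
Reagents that add atoms: hydrogen peroxide (as LiOOH), OO
Why: Hydroperoxide cleavage of an N-acyloxazolidinone: LiOOH attacks the exocyclic imide carbonyl, sulfite reduces the peracid, and any lactone opened by hydroxide should reclose on acidification. The carboxylate is not enolisable under these conditions, so C3' is not at risk.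

Step 4
Reactants: 7 (2S,3S)-2-[4-(benzyloxy)phenyl]-5-oxotetrahydrofuran-3-carboxylic acid
Product: 8 tert-butyl (2S,3S)-2-[4-(benzyloxy)phenyl]-5-oxotetrahydrofuran-3-carboxylate
Conditions: Cl3CC(=NH)Ot-Bu, CH2Cl2–cyclohexane, rt
Reagents that add atoms: tert-butyl 2,2,2-trichloroacetimidate, CC(C)(C)OC(=N)C(Cl)(Cl)Cl
Why: Imidate esterification: the carboxylic acid protonates the trichloroacetimidate and captures the tert-butyl group without activation of the acyl carbon, so neither C3' nor the lactone is touched. The tert-butyl ester is chosen because it resists the enolate and organolithium chemistry that follows.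

Step 5
Reactants: 8 tert-butyl (2S,3S)-2-[4-(benzyloxy)phenyl]-5-oxotetrahydrofuran-3-carboxylate; 9 4-methoxybenzoyl chloride
Product: 10 tert-butyl (2S,3S,4R)-2-[4-(benzyloxy)phenyl]-4-(4-methoxybenzoyl)-5-oxotetrahydrofuran-3-carboxylate
Conditions: LiN(SiMe3)2 (2.1 equiv), THF, −78 °C; then 9, −78 °C; AcOH, −78 °C
Reagents that add atoms: none
Why: Crossed Claisen C-acylation of a lactone enolate: the amide base should remove a proton from the unhindered lactone CH2 (C3) and not the tertiary C3'–H next to the bulky ester, and the second equivalent takes up the more acidic product. C3 of the beta-keto lactone is epimerisable and should settle trans to the C3' ester on protonation.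

Step 6
Reactants: 10 tert-butyl (2S,3S,4R)-2-[4-(benzyloxy)phenyl]-4-(4-methoxybenzoyl)-5-oxotetrahydrofuran-3-carboxylate
Product: 11 tert-butyl (2S,3S,4R)-2-[4-(benzyloxy)phenyl]-4-[(R)-hydroxy(4-methoxyphenyl)methyl]-5-oxotetrahydrofuran-3-carboxylate
Conditions: RuCl[(R,R)-TsDPEN](p-cymene) (2 mol%), HCO2H–Et3N (5:2), CH2Cl2, rt
Reagents that add atoms: none
Why: Asymmetric transfer hydrogenation of an aryl ketone; hydride delivery is catalyst-controlled, and the (R,R) catalyst should give the (R)-carbinol by the usual aryl-ketone model. C3 stays trans to the C3' ester, so the carbinol should be syn to C3, which is the epimer the invertive etherification of step 8 needs.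

Step 7
Reactants: 12 3,5-bis(benzyloxy)phenol
Product: 13 3,5-bis(benzyloxy)-2-bromophenol
Conditions: NBS (1.0 equiv), i-Pr2NH (10 mol%), CH2Cl2, −78 → 0 °C
Reagents that add atoms: N-bromosuccinimide, O=C1CCC(=O)N1Br
Why: Ortho-selective electrophilic bromination of a phenol: the N-bromoamine formed from NBS and the secondary amine is delivered through a hydrogen bond to the hydroxyl, and the only other activated position (C4) is flanked by two benzyloxy groups.

Step 8
Reactants: 11 tert-butyl (2S,3S,4R)-2-[4-(benzyloxy)phenyl]-4-[(R)-hydroxy(4-methoxyphenyl)methyl]-5-oxotetrahydrofuran-3-carboxylate; 13 3,5-bis(benzyloxy)-2-bromophenol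
Product: 14 tert-butyl (2S,3S,4R)-2-[4-(benzyloxy)phenyl]-4-{(S)-[3,5-bis(benzyloxy)-2-bromophenoxy](4-methoxyphenyl)methyl}-5-oxotetrahydrofuran-3-carboxylate
Conditions: PPh3, DIAD, toluene, 0 °C → rt
Reagents that add atoms: none
Why: Mitsunobu etherification: the phenol, made more acidic by the ortho bromine, displaces the oxyphosphonium group in an SN2 step, so C2 is inverted from (R) to the (S) configuration of the target. Toluene and low temperature are chosen to disfavour ionisation of the anisyl carbinol and beta-elimination to the benzylidene lactone.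

Step 9
Reactants: 14 tert-butyl (2S,3S,4R)-2-[4-(benzyloxy)phenyl]-4-{(S)-[3,5-bis(benzyloxy)-2-bromophenoxy](4-methoxyphenyl)methyl}-5-oxotetrahydrofuran-3-carboxylate
Product: 16 tert-butyl (2S,3S)-3-[4-(benzyloxy)phenyl]-2-[(2S,3R)-5,7-bis(benzyloxy)-2-(4-methoxyphenyl)-4-oxochroman-3-yl]-3-hydroxypropanoate, via lithium hemiketal 15 (not isolated)
Conditions: t-BuLi (2.1 equiv), THF–Et2O, −100 °C, then −78 °C; AcOH (THF), −78 °C → rt
Reagents that add atoms: none
Why: Parham cyclisation (halogen–lithium exchange followed by intramolecular acylation of the aryllithium), here with a lactone as the acyl donor. t-BuLi should exchange the C4a–Br bond, which lies between two ether oxygens, much faster at −100 °C than it adds to a carbonyl or removes the C3–H or C3'–H protons, and the second equivalent destroys the tert-butyl bromide formed. The aryllithium, held beside the lactone by the C2–O1 ether tether, adds to the lactone carbonyl C4 in a 6-exo-trig closure that forms the C4–C4a bond and ring C of unit 1. The adduct is the cis-fused lithium hemiketal 15, which should not collapse at −78 °C, so no ketone is exposed to organolithium and a second addition is excluded; on protonation it opens to the C4 ketone and the free C2' carbinol of 16. No stereocentre is made or touched: C2, C3, C3' and C2' keep the configuration set in 14, and the hemiketal carbon of 15 is transient with its configuration dictated by the cis ring fusion. Selectivity for the lactone over the tert-butyl ester rests on ring size (six- against seven-membered closure), on the higher electrophilicity of a gamma-lactone and on the bulk of the tert-butyl group. Epimerisation at C3 and beta-elimination of the ring A phenoxide are held back by the low temperature, by the intramolecular consumption of the only strong base, and by the acetic acid quench at −78 °C.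

Step 10
Reactants: 16 tert-butyl (2S,3S)-3-[4-(benzyloxy)phenyl]-2-[(2S,3R)-5,7-bis(benzyloxy)-2-(4-methoxyphenyl)-4-oxochroman-3-yl]-3-hydroxypropanoate; 17 1,3-bis(benzyloxy)-5-bromobenzene
Product: 18 tert-butyl (2S,3S)-3-[4-(benzyloxy)phenyl]-3-[3,5-bis(benzyloxy)phenoxy]-2-[(2S,3R)-5,7-bis(benzyloxy)-2-(4-methoxyphenyl)-4-oxochroman-3-yl]propanoate
Conditions: 17 (1.5 equiv), [Pd(allyl)Cl]2 (2.5 mol%), RockPhos (7.5 mol%), Cs2CO3 (1.5 equiv), toluene, 80 °C
Reagents that add atoms: none
Why: Palladium-catalysed C–O cross-coupling of a secondary alcohol with an aryl bromide; the bulky biaryl phosphine favours C–O reductive elimination over beta-hydride elimination. Only the O–H bond of the carbinol reacts, so C2' keeps its configuration, and a weak insoluble carbonate is used because the chromanone and the beta-hydroxy ester are base-sensitive.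

Step 11
Reactants: 18 tert-butyl (2S,3S)-3-[4-(benzyloxy)phenyl]-3-[3,5-bis(benzyloxy)phenoxy]-2-[(2S,3R)-5,7-bis(benzyloxy)-2-(4-methoxyphenyl)-4-oxochroman-3-yl]propanoate
Product: 19 (2S,3S)-3-[4-(benzyloxy)phenyl]-3-[3,5-bis(benzyloxy)phenoxy]-2-[(2S,3R)-5,7-bis(benzyloxy)-2-(4-methoxyphenyl)-4-oxochroman-3-yl]propanoic acid
Conditions: 85% aq. H3PO4, toluene, rt
Reagents that add atoms: none
Why: Acidolysis of a tert-butyl ester by alkyl–oxygen cleavage; in the aqueous two-phase medium the tert-butyl cation is trapped by water and should not alkylate the trioxygenated ring. Benzyl ethers and both benzylic aryl ethers should survive this weak acid.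

Step 12
Reactants: 19 (2S,3S)-3-[4-(benzyloxy)phenyl]-3-[3,5-bis(benzyloxy)phenoxy]-2-[(2S,3R)-5,7-bis(benzyloxy)-2-(4-methoxyphenyl)-4-oxochroman-3-yl]propanoic acid
Product: 21 (2S,3R,2'S,3'S)-5,5',7,7'-tetrakis(benzyloxy)-2'-[4-(benzyloxy)phenyl]-2-(4-methoxyphenyl)-[3,3'-bichromane]-4,4'-dione, via mixed trifluoroacetic anhydride 20 (not isolated)
Conditions: (CF3CO)2O, CH2Cl2, 0 °C
Reagents that add atoms: none
Why: Intramolecular Friedel–Crafts acylation through the mixed anhydride 20: the acyl carbon attacks the position ortho to the ether oxygen of the 3,5-bis(benzyloxy)phenoxy ring (both ortho positions are equivalent), closing the six-membered ring C of unit 2. No bond to C2' or C3' is broken, so the trans lactone configuration becomes the cis chromanone, and the low temperature limits acid-catalysed enolisation at C3'.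

Step 13
Reactants: 21 (2S,3R,2'S,3'S)-5,5',7,7'-tetrakis(benzyloxy)-2'-[4-(benzyloxy)phenyl]-2-(4-methoxyphenyl)-[3,3'-bichromane]-4,4'-dione
Product: 22 (2S,3R,2'S,3'S)-5,5',7,7'-tetrahydroxy-2'-(4-hydroxyphenyl)-2-(4-methoxyphenyl)-[3,3'-bichromane]-4,4'-dione
Conditions: H2 (1 atm), 10% Pd/C, EtOAc–MeOH, rt
Reagents that add atoms: none
Why: Hydrogenolysis of five benzyl aryl ethers under neutral conditions; the methyl ether and the ketones are inert, and the reaction is stopped at the calculated uptake to spare the ring C–O bonds at C2 and C2'. The neutral medium should leave the cis unit unepimerised.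

## Compound list

1 | (S)-4-benzyl-1,3-oxazolidin-2-one | O=C1N[C@@H](Cc2ccccc2)CO1 | starting material
2 | methyl 4-chloro-4-oxobutanoate | COC(=O)CCC(Cl)=O | starting material
3 | methyl 4-[(4S)-4-benzyl-2-oxo-1,3-oxazolidin-3-yl]-4-oxobutanoate | COC(=O)CCC(=O)N1[C@@H](Cc2ccccc2)COC1=O | intermediate
4 | 4-(benzyloxy)benzaldehyde | O=Cc1ccc(OCc2ccccc2)cc1 | starting material
5 | methyl (3S,4S)-3-{[(4S)-4-benzyl-2-oxo-1,3-oxazolidin-3-yl]carbonyl}-4-[4-(benzyloxy)phenyl]-4-hydroxybutanoate | COC(=O)C[C@H](C(=O)N1[C@@H](Cc2ccccc2)COC1=O)[C@H](O)c1ccc(OCc2ccccc2)cc1 | intermediate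
6 | (4S)-4-benzyl-3-{[(2S,3S)-2-[4-(benzyloxy)phenyl]-5-oxotetrahydrofuran-3-yl]carbonyl}-1,3-oxazolidin-2-one | O=C1C[C@H](C(=O)N2[C@@H](Cc3ccccc3)COC2=O)[C@@H](c2ccc(OCc3ccccc3)cc2)O1 | intermediate
7 | (2S,3S)-2-[4-(benzyloxy)phenyl]-5-oxotetrahydrofuran-3-carboxylic acid | O=C1C[C@H](C(=O)O)[C@@H](c2ccc(OCc3ccccc3)cc2)O1 | intermediate
8 | tert-butyl (2S,3S)-2-[4-(benzyloxy)phenyl]-5-oxotetrahydrofuran-3-carboxylate | O=C1C[C@H](C(=O)OC(C)(C)C)[C@@H](c2ccc(OCc3ccccc3)cc2)O1 | intermediate
9 | 4-methoxybenzoyl chloride | COc1ccc(C(Cl)=O)cc1 | starting material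
10 | tert-butyl (2S,3S,4R)-2-[4-(benzyloxy)phenyl]-4-(4-methoxybenzoyl)-5-oxotetrahydrofuran-3-carboxylate | COc1ccc(C(=O)[C@@H]2C(=O)O[C@H](c3ccc(OCc4ccccc4)cc3)[C@H]2C(=O)OC(C)(C)C)cc1 | intermediate
11 | tert-butyl (2S,3S,4R)-2-[4-(benzyloxy)phenyl]-4-[(R)-hydroxy(4-methoxyphenyl)methyl]-5-oxotetrahydrofuran-3-carboxylate | COc1ccc([C@H](O)[C@@H]2C(=O)O[C@H](c3ccc(OCc4ccccc4)cc3)[C@H]2C(=O)OC(C)(C)C)cc1 | intermediate
12 | 3,5-bis(benzyloxy)phenol | Oc1cc(OCc2ccccc2)cc(OCc2ccccc2)c1 | starting material
13 | 3,5-bis(benzyloxy)-2-bromophenol | Oc1cc(OCc2ccccc2)cc(OCc2ccccc2)c1Br | intermediate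
14 | tert-butyl (2S,3S,4R)-2-[4-(benzyloxy)phenyl]-4-{(S)-[3,5-bis(benzyloxy)-2-bromophenoxy](4-methoxyphenyl)methyl}-5-oxotetrahydrofuran-3-carboxylate | COc1ccc([C@@H](Oc2cc(OCc3ccccc3)cc(OCc3ccccc3)c2Br)[C@@H]2C(=O)O[C@H](c3ccc(OCc4ccccc4)cc3)[C@H]2C(=O)OC(C)(C)C)cc1 | intermediate
15 | lithium 9b-olate of tert-butyl 7,9-bis(benzyloxy)-2-[4-(benzyloxy)phenyl]-4-(4-methoxyphenyl)-2,3,3a,4-tetrahydro-9bH-furo[3,2-c]chromene-3-carboxylate (cis-fused tetrahedral adduct; C2 S, C3 R, C3' S, C2' S, hemiketal carbon R) | COc1ccc([C@H]2Oc3cc(OCc4ccccc4)cc(OCc4ccccc4)c3[C@]4([O-])O[C@H](c3ccc(OCc5ccccc5)cc3)[C@@H](C(=O)OC(C)(C)C)[C@H]24)cc1.[Li+] | intermediate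
16 | tert-butyl (2S,3S)-3-[4-(benzyloxy)phenyl]-2-[(2S,3R)-5,7-bis(benzyloxy)-2-(4-methoxyphenyl)-4-oxochroman-3-yl]-3-hydroxypropanoate | COc1ccc([C@H]2Oc3cc(OCc4ccccc4)cc(OCc4ccccc4)c3C(=O)[C@@H]2[C@H](C(=O)OC(C)(C)C)[C@H](O)c2ccc(OCc3ccccc3)cc2)cc1 | intermediate
17 | 1,3-bis(benzyloxy)-5-bromobenzene | Brc1cc(OCc2ccccc2)cc(OCc2ccccc2)c1 | starting material
18 | tert-butyl (2S,3S)-3-[4-(benzyloxy)phenyl]-3-[3,5-bis(benzyloxy)phenoxy]-2-[(2S,3R)-5,7-bis(benzyloxy)-2-(4-methoxyphenyl)-4-oxochroman-3-yl]propanoate | COc1ccc([C@H]2Oc3cc(OCc4ccccc4)cc(OCc4ccccc4)c3C(=O)[C@@H]2[C@H](C(=O)OC(C)(C)C)[C@H](Oc2cc(OCc3ccccc3)cc(OCc3ccccc3)c2)c2ccc(OCc3ccccc3)cc2)cc1 | intermediate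
19 | (2S,3S)-3-[4-(benzyloxy)phenyl]-3-[3,5-bis(benzyloxy)phenoxy]-2-[(2S,3R)-5,7-bis(benzyloxy)-2-(4-methoxyphenyl)-4-oxochroman-3-yl]propanoic acid | COc1ccc([C@H]2Oc3cc(OCc4ccccc4)cc(OCc4ccccc4)c3C(=O)[C@@H]2[C@H](C(=O)O)[C@H](Oc2cc(OCc3ccccc3)cc(OCc3ccccc3)c2)c2ccc(OCc3ccccc3)cc2)cc1 | intermediate
20 | (2S,3S)-3-[4-(benzyloxy)phenyl]-3-[3,5-bis(benzyloxy)phenoxy]-2-[(2S,3R)-5,7-bis(benzyloxy)-2-(4-methoxyphenyl)-4-oxochroman-3-yl]propanoic trifluoroacetic anhydride | COc1ccc([C@H]2Oc3cc(OCc4ccccc4)cc(OCc4ccccc4)c3C(=O)[C@@H]2[C@H](C(=O)OC(=O)C(F)(F)F)[C@H](Oc2cc(OCc3ccccc3)cc(OCc3ccccc3)c2)c2ccc(OCc3ccccc3)cc2)cc1 | intermediate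
21 | (2S,3R,2'S,3'S)-5,5',7,7'-tetrakis(benzyloxy)-2'-[4-(benzyloxy)phenyl]-2-(4-methoxyphenyl)-[3,3'-bichromane]-4,4'-dione | COc1ccc([C@H]2Oc3cc(OCc4ccccc4)cc(OCc4ccccc4)c3C(=O)[C@@H]2[C@@H]2C(=O)c3c(OCc4ccccc4)cc(OCc4ccccc4)cc3O[C@@H]2c2ccc(OCc3ccccc3)cc2)cc1 | intermediate
22 | (2S,3R,2'S,3'S)-5,5',7,7'-tetrahydroxy-2'-(4-hydroxyphenyl)-2-(4-methoxyphenyl)-[3,3'-bichromane]-4,4'-dione | COc1ccc([C@H]2Oc3cc(O)cc(O)c3C(=O)[C@@H]2[C@@H]2C(=O)c3c(O)cc(O)cc3O[C@@H]2c2ccc(O)cc2)cc1 | target

## Step count and least certain steps

Total: 13 steps. Longest linear sequence: 12 steps (steps 1–6 and 8–13); step 7 is a one-step branch.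

**Step 9 (key step).** The most likely failure is proton transfer in place of exchange and acylation. The C3–H (alpha to the lactone, beta to the aryloxy group) or the C3'–H could be removed by t-BuLi or by the aryllithium, followed by beta-elimination of the ring A phenoxide or opening of the lactone. A second failure is early collapse of the lithium hemiketal on warming, which exposes the new ketone to base. Fallback, from 14 back to 16 through an open-chain acyl donor: the lactone of 14 is opened with Me(MeO)NH·HCl and AlMe3 to the hydroxy N-methoxy-N-methylamide F1. Its C2' hydroxyl is capped as the triethylsilyl ether F2. Bromine–lithium exchange and cyclisation onto the amide, whose chelated adduct is stable until work-up, would give the silylated chromanone F3. HF·pyridine then removes the silyl group and the route is rejoined at 16.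

**Step 10.** The palladium alkoxide of this hindered benzylic carbinol may undergo beta-hydride elimination faster than C–O reductive elimination, and the carbonate base at 80 °C may enolise C3 (ring-opening or epimerisation of unit 1) or trigger retro-aldol cleavage. Fallback, from 16 and 17 back to 18 without base: 17 is converted (n-BuLi; B(Oi-Pr)3; aq. KHF2) into potassium [3,5-bis(benzyloxy)phenyl]trifluoroborate F4. A copper-mediated oxidative Chan–Lam etherification of 16 with F4 (Cu(OAc)2·H2O, DMAP, 4 Å MS, O2, CH2Cl2, rt) would then give 18.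

**Step 12.** The cis configuration may be lost by enolisation at C3' (of the mixed anhydride or of the new ketone) in the acidic medium, and the C2' benzylic ether may ionise. Fallback, from 19 back to 21 with a preformed acyl electrophile: 1-chloro-N,N,2-trimethylprop-1-en-1-amine in CH2Cl2 converts 19 under neutral conditions into the acyl chloride F5, which is closed at −78 °C with SnCl4 and quenched cold.

**Step 6.** Facial selectivity may be poor if the catalyst preference and the bias of the substituted lactone oppose each other, or reduction may run through the minor C3 epimer. Fallback, from 8 back to 11 by forming the carbinol in the C–C bond-forming step: the lithium enolate of 8 is transmetallated with Cp2ZrCl2 and added to 4-methoxybenzaldehyde (THF, −78 °C), since zirconium enolates of fixed geometry favour syn adducts. 11 is separated by chromatography from its C2 epimer, the (S)-carbinol F6, which can be oxidised with the periodinane DMP to 10 and recycled.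

**Step 7.** Bromination may occur para to the hydroxyl (between the two benzyloxy groups) or twice, i.e. regioselectivity may be poor. Fallback, from 12 back to 13 by directed metalation: 12 is converted (Et2NCOCl, NaH, THF) into 3,5-bis(benzyloxy)phenyl diethylcarbamate F7. Ortho-lithiation between the carbamate and a benzyloxy group (s-BuLi, TMEDA, THF, −78 °C) and quenching with BrCCl2CCl2Br would give the bromo carbamate F8, and hydrolysis (NaOH, EtOH, reflux) gives 13.

## Further compounds

F1 | step 9 | tert-butyl (2S,3R)-2-{(S)-[4-(benzyloxy)phenyl](hydroxy)methyl}-3-{(S)-[3,5-bis(benzyloxy)-2-bromophenoxy](4-methoxyphenyl)methyl}-4-[methoxy(methyl)amino]-4-oxobutanoate | COc1ccc([C@@H](Oc2cc(OCc3ccccc3)cc(OCc3ccccc3)c2Br)[C@H](C(=O)N(C)OC)[C@H](C(=O)OC(C)(C)C)[C@H](O)c2ccc(OCc3ccccc3)cc2)cc1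
F2 | step 9 | triethylsilyl ether of F1 at the C2' oxygen | COc1ccc([C@@H](Oc2cc(OCc3ccccc3)cc(OCc3ccccc3)c2Br)[C@H](C(=O)N(C)OC)[C@H](C(=O)OC(C)(C)C)[C@H](O[Si](CC)(CC)CC)c2ccc(OCc3ccccc3)cc2)cc1
F3 | step 9 | tert-butyl (2S,3S)-3-[4-(benzyloxy)phenyl]-2-[(2S,3R)-5,7-bis(benzyloxy)-2-(4-methoxyphenyl)-4-oxochroman-3-yl]-3-(triethylsilyloxy)propanoate | COc1ccc([C@H]2Oc3cc(OCc4ccccc4)cc(OCc4ccccc4)c3C(=O)[C@@H]2[C@H](C(=O)OC(C)(C)C)[C@H](O[Si](CC)(CC)CC)c2ccc(OCc3ccccc3)cc2)cc1
F4 | step 10 | potassium [3,5-bis(benzyloxy)phenyl]trifluoroborate | [K+].F[B-](F)(F)c1cc(OCc2ccccc2)cc(OCc2ccccc2)c1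
F5 | step 12 | (2S,3S)-3-[4-(benzyloxy)phenyl]-3-[3,5-bis(benzyloxy)phenoxy]-2-[(2S,3R)-5,7-bis(benzyloxy)-2-(4-methoxyphenyl)-4-oxochroman-3-yl]propanoyl chloride | COc1ccc([C@H]2Oc3cc(OCc4ccccc4)cc(OCc4ccccc4)c3C(=O)[C@@H]2[C@H](C(Cl)=O)[C@H](Oc2cc(OCc3ccccc3)cc(OCc3ccccc3)c2)c2ccc(OCc3ccccc3)cc2)cc1
F6 | step 6 | tert-butyl (2S,3S,4R)-2-[4-(benzyloxy)phenyl]-4-[(S)-hydroxy(4-methoxyphenyl)methyl]-5-oxotetrahydrofuran-3-carboxylate | COc1ccc([C@@H](O)[C@@H]2C(=O)O[C@H](c3ccc(OCc4ccccc4)cc3)[C@H]2C(=O)OC(C)(C)C)cc1
F7 | step 7 | 3,5-bis(benzyloxy)phenyl diethylcarbamate | CCN(CC)C(=O)Oc1cc(OCc2ccccc2)cc(OCc2ccccc2)c1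
F8 | step 7 | 3,5-bis(benzyloxy)-2-bromophenyl diethylcarbamate | CCN(CC)C(=O)Oc1cc(OCc2ccccc2)cc(OCc2ccccc2)c1Br
A1 | alternative 1 | (2S,3R)-5,7-bis(benzyloxy)-3-{2-[2,4-bis(benzyloxy)-6-fluorophenyl]-2-oxoethyl}-2-(4-methoxyphenyl)chroman-4-one | COc1ccc([C@H]2Oc3cc(OCc4ccccc4)cc(OCc4ccccc4)c3C(=O)[C@@H]2CC(=O)c2c(F)cc(OCc3ccccc3)cc2OCc2ccccc2)cc1
A2 | alternative 1 | 5,7-bis(benzyloxy)chromone | O=c1ccoc2cc(OCc3ccccc3)cc(OCc3ccccc3)c12
A3 | alternative 1 | (4-methoxyphenyl)zinc chloride | COc1ccc([Zn]Cl)cc1
A4 | alternative 1 | 2-bromo-1-[2,4-bis(benzyloxy)-6-fluorophenyl]ethan-1-one | O=C(CBr)c1c(F)cc(OCc2ccccc2)cc1OCc1ccccc1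
A5 | alternative 2 | methyl 2-[(2S,3R)-7-hydroxy-5-methoxy-2-(4-methoxyphenyl)-4-oxochroman-3-yl]acetate | COc1ccc([C@H]2Oc3cc(O)cc(OC)c3C(=O)[C@@H]2CC(=O)OC)cc1
A6 | alternative 2 | 1,1-dimethoxy-3-(trimethylsilyloxy)buta-1,3-diene | C=C(O[Si](C)(C)C)C=C(OC)OC
A7 | alternative 2 | methyl 2-[(2S,3R)-5-bromo-2-(4-methoxyphenyl)-4-oxo-3,4-dihydro-2H-pyran-3-yl]acetate | COc1ccc([C@H]2OC=C(Br)C(=O)[C@@H]2CC(=O)OC)cc1
A8 | alternative 3 | methyl 2-[(2S,3S,4S)-5,7-bis(benzyloxy)-4-methoxy-2-(4-methoxyphenyl)chroman-3-yl]acetate (2,3-trans, 3,4-trans) | COc1ccc([C@H]2Oc3cc(OCc4ccccc4)cc(OCc4ccccc4)c3[C@@H](OC)[C@@H]2CC(=O)OC)cc1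
A9 | alternative 3 | 2,4-bis(benzyloxy)-6-hydroxybenzaldehyde | O=Cc1c(O)cc(OCc2ccccc2)cc1OCc1ccccc1
A10 | alternative 3 | methyl (E)-4-(4-methoxyphenyl)but-3-enoate | COC(=O)C/C=C/c1ccc(OC)cc1
A11 | alternative 3 | trimethyl orthoformate | COC(OC)OC
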